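**Retrosynthetic overview**

- Target 10 is the dearomatized C-farnesyl derivative of 3,5-dimethylorsellinic acid (DMOA). The bond between the ring quaternary carbon and the farnesyl CH2 is cut into a π-farnesyl electrophile and the DMOA ring as carbon nucleophile; both halves are stored in one achiral, aromatic isomer of the target, the farnesyl ester 8.
- Enabling feature: in the benzene ring of 8 the methyl-bearing carbon C5 lies ortho to the C4 phenol oxygen and para to the C2 phenol oxygen, so it is a vinylogous enolate carbon whose methyl group forbids rearomatization. The C1 carboxylate is at once the allylic leaving group for Pd(0) and the free acid of the target.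
- 8 comes from DMOA 5 and (2E,6E)-farnesyl bromide 6 (carboxylate alkylation); 5 from 2,4,5-trimethylresorcinol 3 (ortho-carboxylation); 3 from 2,4-dihydroxy-3,6-dimethylbenzaldehyde 1 (CHO to CH3).
- Ring order: the only ring, the six-membered carbocycle, is bought as the benzene ring of 1; no ring is formed, and it is dearomatized in the last step.

Key step: step 4

Assumption: for a prochiral phenoxide nucleophile the ligand antipode that gives the (R)-quaternary carbon cannot be predicted with confidence; the two antipodes are equally commercial, and whichever gives that configuration is meant. Compounds 1 and 6, the MMC solution and the Trost ligand are taken as commercial.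

**Step 1**
Reactants: 1 2,4-dihydroxy-3,6-dimethylbenzaldehyde
Product: 3 2,4,5-trimethylbenzene-1,3-diol, via 4-(hydroxymethyl)-2,5-dimethylbenzene-1,3-diol 2 (not isolated)
Conditions: H2 (3 bar), 10% Pd/C, AcOH, cat. HCl, rt
Reagents that add atoms: none
Why: Hydrogenation of the aldehyde to the benzylic alcohol 2 and benzylic hydrogenolysis of its C–O bond, which the ortho- and para-hydroxy groups activate under the acidic Pd/H2 conditions, should give the methyl group; no stereocenter is formed.

**Step 2**
Reactants: 3 2,4,5-trimethylbenzene-1,3-diol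
Product: 5 2,4-dihydroxy-3,5,6-trimethylbenzoic acid (DMOA), via the magnesium O,O-chelate of 2-oxido-4-hydroxy-3,5,6-trimethylbenzoate 4 (not isolated)
Conditions: MMC (2 M in DMF, 6 equiv), 120 °C, N2; then cold 2 M HCl (aq)
Reagents that add atoms: methyl magnesium carbonate (MMC, Stiles reagent), COC(=O)O[Mg]OC
Why: Stiles carboxylation (the MMC variant of the Kolbe–Schmitt reaction) should carboxylate the magnesium phenoxide at the only free ring position, ortho to one hydroxyl and para to the other, and hold the product as the salicylate-type chelate 4 until cold acid releases the acid; no stereocenter is formed.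

**Step 3**
Reactants: 5 2,4-dihydroxy-3,5,6-trimethylbenzoic acid (DMOA); 6 (2E,6E)-farnesyl bromide
Product: 8 (2E,6E)-3,7,11-trimethyldodeca-2,6,10-trien-1-yl 2,4-dihydroxy-3,5,6-trimethylbenzoate, via potassium 2,4-dihydroxy-3,5,6-trimethylbenzoate 7 (not isolated)
Conditions: KHCO3 (1.2 equiv), DMF, 0 °C to rt
Reagents that add atoms: none
Why: Bicarbonate deprotonates only the carboxylic acid and not the phenols, so SN2 alkylation of carboxylate 7 at the primary allylic bromide should give the ester chemoselectively with the 2E,6E geometry untouched.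

**Step 4**
Reactants: 8 (2E,6E)-farnesyl 2,4-dihydroxy-3,5,6-trimethylbenzoate
Product: 10 (3R)-6-hydroxy-2,3,5-trimethyl-4-oxo-3-[(2E,6E)-3,7,11-trimethyldodeca-2,6,10-trien-1-yl]cyclohexa-1,5-diene-1-carboxylic acid, via the bis(triethylammonium) salt of 10 9 (not isolated)
Conditions: Pd2(dba)3·CHCl3 (2.5 mol %), DACH-phenyl Trost ligand (7.5 mol %, using the enantiomer that gives (3R)-10), Et3N (2.0 equiv), degassed toluene, 25–40 °C; then cold 1 M HCl (aq)
Reagents that add atoms: none
Why: Proposed new method: Pd(0)/L* should ionize the allylic C–O bond of 8 (a di-ortho-substituted resorcylate is a better leaving group than acetate) to a cationic syn-π-(2E)-farnesyl complex paired with the DMOA carboxylate, whose 4-phenoxide (held by Et3N) attacks through ring C5 at the unsubstituted CH2 allyl terminus in an outer-sphere step, and tautomerization then gives the vinylogous acid as salt 9; the closest known reaction types are the Pd-catalysed asymmetric allylic dearomatization of naphthols with Trost ligands, the Pd-catalysed asymmetric prenylation and geranylation of prochiral enolates at the CH2 terminus, and the Tsuji–Saegusa allyl β-keto ester chemistry in which one allyl ester is both pro-electrophile and pro-nucleophile. No ring is closed: the existing benzene ring is dearomatized to the cyclohexa-1,5-dienone. The single new stereocenter (C3 of 10, R) is set under catalyst control, by discrimination of the two enantiotopic faces of the planar phenoxide in the chiral pocket of the ligand, with the amide N–H to phenoxide-oxygen hydrogen bond as orienting contact. The step needs C- over O-allylation, which the substrate secures because farnesylation at carboxylate or phenoxide oxygen is reversible under Pd(0), whereas the C-allylated product is removed as its stabilized vinylogous-acid/carboxylate salt and cannot rearomatize (C5 carries a methyl group). It needs C5 over C3 and C1, expected from the resorcinol preference for the carbon ortho to one oxygen and para to the other over the carbon flanked by two ion-paired oxygens and from the carboxylate that shields C1, and it needs linear attack with retention of the 2E geometry, expected because a quaternary carbon cannot form at the tertiary allyl terminus and no σ-allyl forms there. The 1:1 release of electrophile and nucleophile from one molecule excludes double farnesylation, and keeping the temperature at or below 40 °C avoids [3,3] shifts of the product.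

**Compound list**

1 | 2,4-dihydroxy-3,6-dimethylbenzaldehyde | O=Cc1c(O)c(C)c(O)cc1C | starting material
2 | 4-(hydroxymethyl)-2,5-dimethylbenzene-1,3-diol | OCc1c(O)c(C)c(O)cc1C | intermediate
3 | 2,4,5-trimethylbenzene-1,3-diol (2,4,5-trimethylresorcinol) | Cc1c(O)c(C)c(O)cc1C | intermediate
4 | magnesium O,O-chelate of 2-oxido-4-hydroxy-3,5,6-trimethylbenzoate | Cc1c(C)c2C(=O)O[Mg]Oc2c(C)c1O | intermediate
5 | 2,4-dihydroxy-3,5,6-trimethylbenzoic acid (3,5-dimethylorsellinic acid, DMOA) | Cc1c(C)c(C(=O)O)c(O)c(C)c1O | intermediate
6 | (2E,6E)-farnesyl bromide ((2E,6E)-1-bromo-3,7,11-trimethyldodeca-2,6,10-triene) | CC(C)=CCC/C(C)=C/CC/C(C)=C/CBr | starting material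
7 | potassium 2,4-dihydroxy-3,5,6-trimethylbenzoate | Cc1c(C)c(C(=O)[O-])c(O)c(C)c1O.[K+] | intermediate
8 | (2E,6E)-3,7,11-trimethyldodeca-2,6,10-trien-1-yl 2,4-dihydroxy-3,5,6-trimethylbenzoate | CC(C)=CCC/C(C)=C/CC/C(C)=C/COC(=O)c1c(C)c(C)c(O)c(C)c1O | intermediate
9 | bis(triethylammonium) (3R)-2,3,5-trimethyl-6-oxido-4-oxo-3-[(2E,6E)-farnesyl]cyclohexa-1,5-diene-1-carboxylate | CC(C)=CCC/C(C)=C/CC/C(C)=C/C[C@@]1(C)C(=O)C(C)=C([O-])C(C(=O)[O-])=C1C.CC[NH+](CC)CC.CC[NH+](CC)CC | intermediate
10 | (3R)-6-hydroxy-2,3,5-trimethyl-4-oxo-3-[(2E,6E)-3,7,11-trimethyldodeca-2,6,10-trien-1-yl]cyclohexa-1,5-diene-1-carboxylic acid | CC(C)=CCC/C(C)=C/CC/C(C)=C/C[C@@]1(C)C(=O)C(C)=C(O)C(C(=O)O)=C1C | target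

Total step count: 4
Longest linear sequence: 4 steps (1 to 10)

**Steps most likely to fail**

1. Step 4 (Proposed new method). The enantiofacial control at the phenoxide may be poor, the allyl unit may go to C3 or to the carboxylate-bearing C1 (with loss of CO2) instead of C5, or the π-farnesyl complex may be lost by elimination to farnesenes. The fallback uses known chemistry: it sets out from 5 and comes back at 10. Carboxylate alkylation of 5 with allyl bromide (KHCO3, DMF) should give allyl 2,4-dihydroxy-3,5,6-trimethylbenzoate F1. Base-mediated alkylative dearomatization of F1 (LiHMDS, THF, 0 °C, then 6) should give the racemic allyl ester of 10 F2. Preparative chiral-phase SFC should separate the (3R)-allyl ester F3 from the (3S)-antipode F4, which is set aside. Deallylation of F3 (cat. Pd(PPh3)4, morpholine, THF, rt) should release 10.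

2. Step 2. Carboxylation at the hindered position next to a methyl group may stay incomplete, and CO2 may be lost again during heating or acidic work-up. The fallback sets out from 3 and comes back at 5. Vilsmeier–Haack formylation of 3 (POCl3, DMF, MeCN; aqueous hydrolysis) should give 2,4-dihydroxy-3,5,6-trimethylbenzaldehyde F5, and Lindgren–Pinnick oxidation of F5 (NaClO2, NaH2PO4, sulfamic acid, aqueous dioxane, 0 °C to rt) should give 5.

3. Step 3. Alkylation may spill over to the 4-phenol oxygen or to ring carbon, or the allylic bromide may ionize and scramble its geometry. The fallback sets out from 5 and comes back at 8. Acetonide formation (acetone, TFAA, TFA, 0 °C to rt) should give 7-hydroxy-2,2,5,6,8-pentamethyl-4H-1,3-benzodioxin-4-one F6. Ring-opening transesterification of F6 with sodium (2E,6E)-farnesoxide (commercial (2E,6E)-farnesol, NaH, THF, 0 °C to rt) should give 8 with loss of acetone.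

**Further compounds**

F1 | step 4 | allyl 2,4-dihydroxy-3,5,6-trimethylbenzoate | C=CCOC(=O)c1c(C)c(C)c(O)c(C)c1O
F2 | step 4 | racemic allyl 6-hydroxy-2,3,5-trimethyl-4-oxo-3-[(2E,6E)-farnesyl]cyclohexa-1,5-diene-1-carboxylate | CC(C)=CCC/C(C)=C/CC/C(C)=C/CC1(C)C(=O)C(C)=C(O)C(C(=O)OCC=C)=C1C
F3 | step 4 | allyl (3R)-6-hydroxy-2,3,5-trimethyl-4-oxo-3-[(2E,6E)-farnesyl]cyclohexa-1,5-diene-1-carboxylate | CC(C)=CCC/C(C)=C/CC/C(C)=C/C[C@@]1(C)C(=O)C(C)=C(O)C(C(=O)OCC=C)=C1C
F4 | step 4 | allyl (3S)-6-hydroxy-2,3,5-trimethyl-4-oxo-3-[(2E,6E)-farnesyl]cyclohexa-1,5-diene-1-carboxylate | CC(C)=CCC/C(C)=C/CC/C(C)=C/C[C@]1(C)C(=O)C(C)=C(O)C(C(=O)OCC=C)=C1C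
F5 | step 2 | 2,4-dihydroxy-3,5,6-trimethylbenzaldehyde | O=Cc1c(C)c(C)c(O)c(C)c1O
F6 | step 3 | 7-hydroxy-2,2,5,6,8-pentamethyl-4H-1,3-benzodioxin-4-one | CC1(C)OC(=O)c2c(C)c(C)c(O)c(C)c2O1
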